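Take a small charge of catalyst, 1.3 mM against 0.63 M of starting material, and ask what it is worth at a fixed conversion, not at a fixed time.

| setting | north | north-west | flask |
|---|---|---|---|
| starting material | 0.63 M | 0.63 M | 0.63 M |
| partner | 0.756 M | 0.38 M | 0.756 M |
| catalyst | 1.3 mM | 1.3 mM | 1.3 mM |
| remark | the very flask that is asked about, followed so far | run made earlier |  |

| run | time / h | product / % |
|---|---|---|
| north | 0.200 | 2.1 |
| north | 0.417 | 5.1 |
| north | 1.00 | 10.6 |
| north | 2.50 | 21.9 |
| north-west | 4.00 | 15.6 |
| north-west | 8.00 | 24.4 |
| north-west | 10.0 | 26.1 |
| north-west | 15.0 | 32.5 |

(scatter of a reading: 0.3 percentage points)

1. factor on the rate of making product when 20% of the starting material are converted if partner is charged twice over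
2. factor on the rate when 20% of the starting material are converted if catalyst is charged at 6.0 mM instead

- no earlier run changes the charge of catalyst; that part of a forecast is a guess

Begin with the main step by itself, its rate proportional to starting material, partner and working catalyst. At 20% conversion the north flask holds 0.630 M of partner, and a doubled charge of 1.51 M would hold 1.39 M. Starting material is equal in the two, so the factor is 2.20. For catalyst, assume first order, which is a guess, and the factor is 4.62.

Now add loss of working catalyst. Integrate the main step with constant catalyst and read an apparent constant: 0.155 M⁻¹ h⁻¹ from the north run at 1.00 h, and 0.130 M⁻¹ h⁻¹ from the north-west run at 4.00 h. Treat each as the working catalyst at half the time of its reading, taking partner as first order. The fall between those two moments then gives the catalyst clock, the fraction of working catalyst lost per hour: 0.120 h⁻¹, a reading that carries the scatter of 0.3 percentage points.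

At a fixed conversion, the clock counts the time taken to get there. Read between the north readings, 20% comes at about 2.25 h, where the clock estimates 76.3% of the catalyst still working. Estimate the time with doubled partner as about 1.07 h, with 87.9% working by the clock, and with 6.0 mM of catalyst as about 0.487 h, with 94.3% working by the clock.

Then the rest: the north-west constant of 0.102 M⁻¹ h⁻¹ at 15.0 h reads as a loss that slows later, but the estimated 2.25 h in the north flask is earlier, so leave that out of this reckoning. My reckoning commits to 2.53 for partner and 5.70 for catalyst.

The forecast, which took the drift to suggest “slow catalyst death”, stood at 2.4 and 5, below my reckoning on each.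

The simulation gives 2.48 for partner and 5.52 for catalyst.

    starting material + partner + catalyst → product + catalyst, rate k1*[starting material]*[partner]*[catalyst]/(1 + ([starting material]/sat1)) (2.00 M, k = 160 M⁻² h⁻¹)
    catalyst ⇌ dormant form (K = 1.60, k = 0.110 h⁻¹)

In the flask, the time to 20% conversion read from the north run, about 2.25 h, is shorter than the relaxation half-life of catalyst and dormant form, both ways together, 3.88 h; the clock prices that time at 23.7% of the catalyst lost, and 20.3% of the catalyst stands as dormant form at that conversion. With catalyst at 6.0 mM, the estimated time to the same conversion, about 0.487 h, is far shorter than that half-life; the clock gives 5.68%, and the share of dormant form at that conversion is 4.68%.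

(Readings and results were computed with constants of no real substance, noise included.)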